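**Plan**

- Retrosynthetic cuts, in order: the two MOM ethers and the C4 ketone level; the aryl ether bond O1–C8a of ring C; the two carbinol C–H bonds of an anti-1,3-diol (back to a 1,3-diketone); C2–C3 (Claisen condensation of the ring A methyl ketone with the ring B ester); the aryl–prenyl bonds at C6 and C8 and the C–I bonds before them.
- Forward: ring A is dressed first on 1-(2-bromo-4-hydroxyphenyl)ethanone (diiodination, MOM ether, twofold Stille prenylation), the C2–C3 bond brings in ring B, the diketone is reduced to the diol, and ring C is closed last; C4 oxidation and MOM removal finish.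
- Enabling feature: O1 joins the C2 carbinol carbon to the aromatic carbon C8a of ring A, so ring C can be closed from the arene side at a C8a bromide while the C2–O bond stays intact.
- Stereochemistry: C2 (S) comes from catalyst-controlled transfer hydrogenation with RuCl(p-cymene)[(S,S)-TsDPEN] and passes through the ring closure with retention; the C4 carbinol centre made alongside is erased by oxidation.

Key step: step 7

Remark: flavanone numbering (O1, C2, C3, C4, C4a, C5–C8, C8a; ring B primed) is used for all compounds, open-chain ones included; prenyl = 3-methylbut-2-enyl, MOM = methoxymethyl.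

Remark: where two like sites react in one flask (steps 1, 3, 6 and 9), the less hindered or more electrophilic site is assumed to react first; the order has no bearing on the product.

**Step 1**
Reactants: 1 1-(2-bromo-4-hydroxyphenyl)ethanone
Product: 3 1-(2-bromo-4-hydroxy-3,5-diiodophenyl)ethanone, via monoiodide 2 (not isolated)
Conditions: N-iodosuccinimide (2.2 equiv), CF3CO2H (cat.), MeCN, rt
Reagents that add atoms: N-iodosuccinimide, O=C1CCC(=O)N1I
Why: Electrophilic aromatic iodination goes to the two positions ortho to the free phenol (the later C6 and C8), the para position being blocked by the acetyl group and ring iodination being much faster than enolisation of the ketone.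

**Step 2**
Reactants: 3 1-(2-bromo-4-hydroxy-3,5-diiodophenyl)ethanone
Product: 4 1-[2-bromo-3,5-diiodo-4-(methoxymethoxy)phenyl]ethanone
Conditions: MOMCl, K2CO3, DMF, 0 °C to rt
Reagents that add atoms: chloromethyl methyl ether, COCCl
Why: Williamson-type O-alkylation of the acidic 2,6-diiodophenoxide with the highly reactive chloromethyl ether should give the MOM acetal, which masks the phenol through the basic and organometallic steps.

**Step 3**
Reactants: 4 1-[2-bromo-3,5-diiodo-4-(methoxymethoxy)phenyl]ethanone; 5 tributyl(3-methylbut-2-enyl)stannane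
Product: 7 1-[2-bromo-4-(methoxymethoxy)-3,5-bis(3-methylbut-2-enyl)phenyl]ethanone, via monoprenyl iodide 6 (not isolated)
Conditions: Pd(PPh3)4 (cat.), DMF, 80 °C
Reagents that add atoms: none
Why: Stille cross-coupling, in which zerovalent palladium should add to the two C–I bonds well before the doubly flanked C–Br bond and the η3-prenyl palladium intermediate should reductively eliminate at its unsubstituted terminus to give the linear prenyl arene.

**Step 4**
Reactants: 8 methyl 4-hydroxybenzoate
Product: 9 methyl 4-(methoxymethoxy)benzoate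
Conditions: MOMCl, K2CO3, acetone, rt
Reagents that add atoms: chloromethyl methyl ether, COCCl
Why: Williamson-type O-alkylation of the phenoxide under conditions that leave the methyl ester untouched.

**Step 5**
Reactants: 7 1-[2-bromo-4-(methoxymethoxy)-3,5-bis(3-methylbut-2-enyl)phenyl]ethanone; 9 methyl 4-(methoxymethoxy)benzoate
Product: 10 1-[2-bromo-4-(methoxymethoxy)-3,5-bis(3-methylbut-2-enyl)phenyl]-3-[4-(methoxymethoxy)phenyl]propane-1,3-dione
Conditions: NaH, THF, 65 °C; then AcOH, 0 °C
Reagents that add atoms: none
Why: Crossed Claisen condensation, in which the sodium enolate of the methyl ketone is acylated by the non-enolisable benzoate to form C2–C3 and deprotonation of the 1,3-diketone drives the equilibrium.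

**Step 6**
Reactants: 10 1-[2-bromo-4-(methoxymethoxy)-3,5-bis(3-methylbut-2-enyl)phenyl]-3-[4-(methoxymethoxy)phenyl]propane-1,3-dione
Product: 12 (1S,3S)-1-[2-bromo-4-(methoxymethoxy)-3,5-bis(3-methylbut-2-enyl)phenyl]-3-[4-(methoxymethoxy)phenyl]propane-1,3-diol, via hydroxy ketone 11 (not isolated)
Conditions: RuCl(p-cymene)[(S,S)-TsDPEN] (cat.), HCO2H/Et3N (5:2), CH2Cl2, 40 °C
Reagents that add atoms: none
Why: Noyori asymmetric transfer hydrogenation, in which the Ru–H/N–H pair of the (S,S)-TsDPEN complex should deliver hydride to each aryl ketone on the face fixed by the arene–aryl CH/π contact, giving S at both carbinols (the anti diol) under catalyst control while the alkenes, MOM ethers and aryl bromide stay inert.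

**Step 7**
Reactants: 12 (1S,3S)-1-[2-bromo-4-(methoxymethoxy)-3,5-bis(3-methylbut-2-enyl)phenyl]-3-[4-(methoxymethoxy)phenyl]propane-1,3-diol
Product: 13 (2S,4S)-7-(methoxymethoxy)-2-[4-(methoxymethoxy)phenyl]-6,8-bis(3-methylbut-2-enyl)-3,4-dihydro-2H-chromen-4-ol
Conditions: Pd(OAc)2 (5 mol%), 2-(di-tert-butylphosphino)-1,1'-binaphthyl (6 mol%), Cs2CO3, toluene, 80 °C
Reagents that add atoms: none
Why: Zerovalent palladium, generated in situ from Pd(OAc)2 and the phosphine, adds oxidatively to the C8a–Br bond, the C2 hydroxyl is deprotonated by Cs2CO3 and binds to the metal as an alkoxide, and C–O reductive elimination from the resulting seven-membered oxapalladacycle forms O1–C8a. The closest known reaction type is the palladium-catalysed intramolecular etherification of aryl bromides with pendant secondary alcohols (Buchwald–Hartwig-type C–O coupling), which is known to turn enantioenriched carbinols into chromans without erosion. Ring C, the only ring made here, closes in a 6-exo sense at the aryl carbon. No new stereocenter arises: the C2–O bond set in step 6 is never broken, so C2 stays S, and C4 is a spectator, which makes the product the 2,4-cis flavan-4-ol. The step needs site selectivity between the two hydroxyls and reductive elimination in preference to β-hydride elimination; the first follows from ring size, since the C4 hydroxyl could only give a four-membered ether, and the second from the bulky, electron-rich di-tert-butyl biaryl phosphine together with the favourable six-ring geometry. Carbopalladation of the neighbouring C8 prenyl group is not expected, because it would have to be a 4-exo or 5-endo addition to a trisubstituted alkene, and keeping C4 at the alcohol level excludes retro-aldol cleavage or dehydration under the basic conditions.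

**Step 8**
Reactants: 13 (2S,4S)-7-(methoxymethoxy)-2-[4-(methoxymethoxy)phenyl]-6,8-bis(3-methylbut-2-enyl)-3,4-dihydro-2H-chromen-4-ol
Product: 14 (2S)-7-(methoxymethoxy)-2-[4-(methoxymethoxy)phenyl]-6,8-bis(3-methylbut-2-enyl)-2,3-dihydrochromen-4-one
Conditions: Dess–Martin periodinane, CH2Cl2, 0 °C to rt
Reagents that add atoms: none
Why: Dess–Martin oxidation of the secondary benzylic carbinol to the C4 ketone under non-basic conditions that should leave the C2 ether centre and the prenyl alkenes untouched.

**Step 9**
Reactants: 14 (2S)-7-(methoxymethoxy)-2-[4-(methoxymethoxy)phenyl]-6,8-bis(3-methylbut-2-enyl)-2,3-dihydrochromen-4-one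
Product: 16 (2S)-7-hydroxy-2-(4-hydroxyphenyl)-6,8-bis(3-methylbut-2-enyl)-2,3-dihydrochromen-4-one, via 7-O-MOM flavanone 15 (not isolated)
Conditions: HCl (1 M), MeOH, 40 °C
Reagents that add atoms: none
Why: Acid-catalysed acetal cleavage (transacetalisation of the MOM groups to methanol) should free both phenols, dilute acid at mild temperature being chosen so that no prenyl group cyclises onto the new 7-hydroxyl and, with no base present, the flavanone does not open to the chalcone and racemise C2.

**Compound list**

1 | 1-(2-bromo-4-hydroxyphenyl)ethanone | CC(=O)c1ccc(O)cc1Br | starting material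
2 | 1-(2-bromo-4-hydroxy-5-iodophenyl)ethanone | CC(=O)c1cc(I)c(O)cc1Br | intermediate (not isolated)
3 | 1-(2-bromo-4-hydroxy-3,5-diiodophenyl)ethanone | CC(=O)c1cc(I)c(O)c(I)c1Br | intermediate
4 | 1-[2-bromo-3,5-diiodo-4-(methoxymethoxy)phenyl]ethanone | CC(=O)c1cc(I)c(OCOC)c(I)c1Br | intermediate
5 | tributyl(3-methylbut-2-enyl)stannane | CCCC[Sn](CCCC)(CCCC)CC=C(C)C | starting material
6 | 1-[2-bromo-3-iodo-4-(methoxymethoxy)-5-(3-methylbut-2-enyl)phenyl]ethanone | CC(=O)c1cc(CC=C(C)C)c(OCOC)c(I)c1Br | intermediate (not isolated)
7 | 1-[2-bromo-4-(methoxymethoxy)-3,5-bis(3-methylbut-2-enyl)phenyl]ethanone | CC(=O)c1cc(CC=C(C)C)c(OCOC)c(CC=C(C)C)c1Br | intermediate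
8 | methyl 4-hydroxybenzoate | COC(=O)c1ccc(O)cc1 | starting material
9 | methyl 4-(methoxymethoxy)benzoate | COC(=O)c1ccc(OCOC)cc1 | intermediate
10 | 1-[2-bromo-4-(methoxymethoxy)-3,5-bis(3-methylbut-2-enyl)phenyl]-3-[4-(methoxymethoxy)phenyl]propane-1,3-dione (drawn as the diketo form) | O=C(CC(=O)c1ccc(OCOC)cc1)c1cc(CC=C(C)C)c(OCOC)c(CC=C(C)C)c1Br | intermediate
11 | (3S)-3-[2-bromo-4-(methoxymethoxy)-3,5-bis(3-methylbut-2-enyl)phenyl]-3-hydroxy-1-[4-(methoxymethoxy)phenyl]propan-1-one | O[C@@H](CC(=O)c1ccc(OCOC)cc1)c1cc(CC=C(C)C)c(OCOC)c(CC=C(C)C)c1Br | intermediate (not isolated)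
12 | (1S,3S)-1-[2-bromo-4-(methoxymethoxy)-3,5-bis(3-methylbut-2-enyl)phenyl]-3-[4-(methoxymethoxy)phenyl]propane-1,3-diol (anti diol) | O[C@@H](C[C@H](O)c1ccc(OCOC)cc1)c1cc(CC=C(C)C)c(OCOC)c(CC=C(C)C)c1Br | intermediate
13 | (2S,4S)-7-(methoxymethoxy)-2-[4-(methoxymethoxy)phenyl]-6,8-bis(3-methylbut-2-enyl)-3,4-dihydro-2H-chromen-4-ol (2,4-cis) | CC(C)=CCc1cc2c(c(CC=C(C)C)c1OCOC)O[C@H](c1ccc(OCOC)cc1)C[C@@H]2O | intermediate
14 | (2S)-7-(methoxymethoxy)-2-[4-(methoxymethoxy)phenyl]-6,8-bis(3-methylbut-2-enyl)-2,3-dihydrochromen-4-one | CC(C)=CCc1cc2c(c(CC=C(C)C)c1OCOC)O[C@H](c1ccc(OCOC)cc1)CC2=O | intermediate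
15 | (2S)-2-(4-hydroxyphenyl)-7-(methoxymethoxy)-6,8-bis(3-methylbut-2-enyl)-2,3-dihydrochromen-4-one | CC(C)=CCc1cc2c(c(CC=C(C)C)c1OCOC)O[C@H](c1ccc(O)cc1)CC2=O | intermediate (not isolated)
16 | (2S)-7-hydroxy-2-(4-hydroxyphenyl)-6,8-bis(3-methylbut-2-enyl)-2,3-dihydrochromen-4-one | CC(C)=CCc1cc2c(c(CC=C(C)C)c1O)O[C@H](c1ccc(O)cc1)CC2=O | target

**Count and risks**

Total step count: 9. Longest linear sequence: 8 steps (steps 1, 2, 3, 5, 6, 7, 8, 9 from compound 1); step 4 is the side branch.

Steps most likely to fail:

Step 7. The palladium alkoxide may undergo β-hydride elimination, which would oxidise the C2 carbinol and reduce off the bromide. Oxidative addition into the doubly ortho-flanked C8a–Br bond may also be too slow. The fallback leaves palladium for a copper-mediated Ullmann closure on a more reactive halide. It sets out from diol 12, which is first converted by aromatic Finkelstein exchange (CuI, NaI, trans-N,N'-dimethylcyclohexane-1,2-diamine, dioxane, 110 °C) into (1S,3S)-1-[2-iodo-4-(methoxymethoxy)-3,5-bis(3-methylbut-2-enyl)phenyl]-3-[4-(methoxymethoxy)phenyl]propane-1,3-diol F1. Intramolecular O-arylation with monovalent copper (CuI, 3,4,7,8-tetramethyl-1,10-phenanthroline, Cs2CO3, toluene, 110 °C) then closes ring C, again with the C2–O bond untouched, and the route is rejoined at flavan-4-ol 13. Copper alkoxides have no facile β-hydride pathway.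

Step 3. Insertion into the C–Br bond may compete. The prenyl group may be transferred through its substituted terminus to give reverse-prenyl isomers. Coupling at the hindered iodide between bromine and the MOM ether may stall with protodeiodination. The fallback separates C–C coupling from construction of the trisubstituted alkene. It sets out from diiodide 4, which is coupled with allyltributylstannane (Pd(PPh3)4, DMF, 60 °C), a symmetrical and faster allyl donor, to give 1-[2-bromo-4-(methoxymethoxy)-3,5-di(prop-2-enyl)phenyl]ethanone F2. Twofold olefin cross-metathesis with 2-methylbut-2-ene (second-generation Grubbs catalyst RuCl2(=CHPh)(H2IMes)(PCy3), CH2Cl2, 40 °C) turns both allyl groups into prenyl groups, and the route is rejoined at ketone 7.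

Step 5. C-acylation by the electron-rich benzoate may be sluggish, so that self-condensation of the ketone enolate or retro-Claisen cleavage takes over. The fallback replaces the acylation by an aldol addition and oxidation. It sets out from ketone 7, whose lithium enolate (LDA, THF, –78 °C) is added to purchased 4-(methoxymethoxy)benzaldehyde F3 to give racemic 1-[2-bromo-4-(methoxymethoxy)-3,5-bis(3-methylbut-2-enyl)phenyl]-3-hydroxy-3-[4-(methoxymethoxy)phenyl]propan-1-one F4. Dess–Martin oxidation of this β-hydroxy ketone returns the route at diketone 10, where the stereochemistry is set afresh in step 6.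

**Further compounds**

F1 | step 7 | (1S,3S)-1-[2-iodo-4-(methoxymethoxy)-3,5-bis(3-methylbut-2-enyl)phenyl]-3-[4-(methoxymethoxy)phenyl]propane-1,3-diol | O[C@@H](C[C@H](O)c1ccc(OCOC)cc1)c1cc(CC=C(C)C)c(OCOC)c(CC=C(C)C)c1I
F2 | step 3 | 1-[2-bromo-4-(methoxymethoxy)-3,5-di(prop-2-enyl)phenyl]ethanone | CC(=O)c1cc(CC=C)c(OCOC)c(CC=C)c1Br
F3 | step 5 | 4-(methoxymethoxy)benzaldehyde (purchased) | COCOc1ccc(C=O)cc1
F4 | step 5 | racemic 1-[2-bromo-4-(methoxymethoxy)-3,5-bis(3-methylbut-2-enyl)phenyl]-3-hydroxy-3-[4-(methoxymethoxy)phenyl]propan-1-one | O=C(CC(O)c1ccc(OCOC)cc1)c1cc(CC=C(C)C)c(OCOC)c(CC=C(C)C)c1Br
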